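**Retrosynthetic overview**
The strategy rests on the hexasubstituted ring A (C4a, C5, C6, C7, C8, C8a). Its four adjacent oxygenated carbons C5–C8 are the four ring carbons of dimethyl squarate: the C6/C7 methoxyls are the squarate enol ethers and the C5/C8 oxygens are its two carbonyls. C4a=C8a is the free enol-ether C=C of a 2-aryl-4H-pyran-4-one.
The 4'-O-benzyl group (hydrogenolysis) and the 8-O-methyl group come off first; 5-OH is hydrogen-bonded to C4=O and so is told apart from 8-OH. Ring A then opens retro-electrocyclically to a 4-hydroxy-4-(pyranonyl)cyclobutenone, made from a 5-metalated pyranone and dimethyl squarate.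
The 5-iodopyranone comes from C-acylation of the enolate of 3-iodo-4-methoxybut-3-en-2-one with O-benzylsyringoyl chloride, followed by acid cyclization.
Ring order: B is bought (syringic acid), C is closed by addition–elimination, the four-membered ring is attached, and A is formed last.

Key step: step 8

Remark: the target has no stereocentre and no stereogenic double bond, so no enantiocontrol is needed. The two transient stereocentres on the way (the cyclobutenone carbinol and the ring-fusion carbon of the dienone) are racemic and are erased on aromatization.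

**Step 1**
Reactants: 1 syringic acid
Product: 2 benzyl 4-(benzyloxy)-3,5-dimethoxybenzoate
Conditions: BnBr (2.3 equiv), K2CO3 (3 equiv), DMF, 60 °C
Reagents that add atoms: benzyl bromide, BrCc1ccccc1
Why: Williamson O-alkylation of the phenolate and SN2 esterification of the carboxylate run together, so exhaustive benzylation removes any selectivity question.

**Step 2**
Reactants: 2 benzyl 4-(benzyloxy)-3,5-dimethoxybenzoate
Product: 3 4-(benzyloxy)-3,5-dimethoxybenzoic acid
Conditions: aq NaOH (2 M), MeOH–THF, 60 °C; then 1 M HCl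
Reagents that add atoms: sodium hydroxide, [Na+].[OH-]
Why: Saponification (BAc2 ester hydrolysis) cleaves only the benzyl ester, because aryl benzyl and aryl methyl ethers are inert to aqueous hydroxide.

**Step 3**
Reactants: 3 4-(benzyloxy)-3,5-dimethoxybenzoic acid
Product: 4 4-(benzyloxy)-3,5-dimethoxybenzoyl chloride
Conditions: (COCl)2 (1.3 equiv), DMF (cat.), CH2Cl2, 0 °C → rt; concentrated and used crude
Reagents that add atoms: oxalyl chloride, O=C(Cl)C(=O)Cl
Why: Vilsmeier-type activation with oxalyl chloride/DMF forms the acid chloride under mild conditions that leave the ethers intact, and the by-products are gases.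

**Step 4**
Reactants: 5 (E)-4-methoxybut-3-en-2-one
Product: 7 (Z)-3-iodo-4-methoxybut-3-en-2-one, via iodoacetoxy adduct 6 (not isolated)
Conditions: NIS (1.2 equiv), AcOH (2 equiv), CH2Cl2, rt, dark; then Et3N (3 equiv), 0 °C → rt
Reagents that add atoms: N-iodosuccinimide, O=C1CCC(=O)N1I
Why: Electrophilic iodoacetoxylation of the push–pull enol ether puts iodine on the nucleophilic α-carbon C3 and E1cB elimination of acetic acid restores the enone, a sequence known for β-alkoxyacrylates and β-alkoxyenones; the more stable Z isomer (OMe anti to acetyl) is expected and the geometry has no later consequence.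

**Step 5**
Reactants: 7 (Z)-3-iodo-4-methoxybut-3-en-2-one, 4 4-(benzyloxy)-3,5-dimethoxybenzoyl chloride
Product: 9 (Z)-1-[4-(benzyloxy)-3,5-dimethoxyphenyl]-4-iodo-5-methoxypent-4-ene-1,3-dione, via lithium enolate 8 (not isolated)
Conditions: 7 (2.1 equiv), LiHMDS (2.1 equiv), THF, −78 °C; then 4 (1.0 equiv), −78 °C; AcOH quench at −78 °C
Reagents that add atoms: none
Why: Only the methyl group can be deprotonated, and crossed Claisen-type C-acylation of lithium enolates of 4-methoxybut-3-en-2-ones with acid chlorides is the established entry to γ-pyrone precursors; the second equivalent of enolate absorbs the acidic proton of the 1,3-diketone and the low temperature holds back dehydroiodination.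

**Step 6**
Reactants: 9 (Z)-1-[4-(benzyloxy)-3,5-dimethoxyphenyl]-4-iodo-5-methoxypent-4-ene-1,3-dione
Product: 10 2-[4-(benzyloxy)-3,5-dimethoxyphenyl]-5-iodo-4H-pyran-4-one
Conditions: TFA (0.1–0.2 equiv), toluene, rt
Reagents that add atoms: none
Why: The enol oxygen of the aroyl ketone adds to the activated methoxyvinyl carbon C5 (6-endo oxa-Michael addition) and methanol is expelled (addition–elimination cyclocondensation), which closes ring C irreversibly with the iodine fixed at pyranone C5.

**Step 7**
Reactants: 10 2-[4-(benzyloxy)-3,5-dimethoxyphenyl]-5-iodo-4H-pyran-4-one, 11 dimethyl squarate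
Product: 13 (±)-4-{6-[4-(benzyloxy)-3,5-dimethoxyphenyl]-4-oxo-4H-pyran-3-yl}-4-hydroxy-2,3-dimethoxycyclobut-2-en-1-one, via pyranonylmagnesium chloride 12 (not isolated)
Conditions: iPrMgCl·LiCl (1.1 equiv), THF, −40 °C; then 11 (1.3 equiv) in THF, −78 → −40 °C; sat. aq NH4Cl at −40 °C; acid-free work-up and buffered silica
Reagents that add atoms: none
Why: Proposed new method: the iodine sits on the electron-poor α-carbon of a vinylogous ester, so I/Mg exchange should be fast at low temperature and give the sp2 Grignard 12, which is kept cold to suppress anti β-elimination of the ring oxygen and then adds 1,2 to one of the two equivalent, strongly electrophilic carbonyls of 11; the closest known reaction types are the I/Mg exchange of 3-iodochromones and 5-iodo-1,3-dioxin-4-ones and the 1,2-addition of organolithium and Grignard reagents to squarate esters; the new carbinol centre is formed racemic, and the symmetry of 11 removes any regiochemical question.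

**Step 8**
Reactants: 13 (±)-4-{6-[4-(benzyloxy)-3,5-dimethoxyphenyl]-4-oxo-4H-pyran-3-yl}-4-hydroxy-2,3-dimethoxycyclobut-2-en-1-one
Product: 16 4'-benzyloxy-5,8-dihydroxy-6,7,3',5'-tetramethoxyflavone, via dienylketene 14 (not isolated), via cyclohexadienone 15 (not isolated)
Conditions: degassed p-xylene (dilute), 130–138 °C, Ar
Reagents that add atoms: none
Why: Proposed new method: heat opens the cyclobutenone by conrotatory 4π electrocyclic cleavage of its C1–C4 bond to dienylketene 14, in which the ketene C=C, the former ring alkene and the pyranone C5=C6 bond form a hexatriene that closes by disrotatory 6π electrocyclization (ketene carbon, future C8, to pyranone C6, future C8a) to dienone 15, and enolization with loss of the C8a hydrogen then gives hydroquinone 16. The closest known reaction type is the Moore rearrangement (Moore–Liebeskind benzannulation) of squarate-derived 4-alkenyl- and 4-(hetero)aryl-4-hydroxycyclobutenones, and the untested element is a 4-pyranone enol-ether bond, attached through its α-carbon, as the 2π partner. Ring A is the only ring closed, by 6π electrocyclization followed by aromatizing tautomerization, and release of four-ring strain plus the gain of a benzenoid ring and of the restored pyranone makes the sequence irreversible. No lasting stereocentre is formed, since C8a of 15 is transient and racemic and the carbinol centre of 13 becomes aromatic C5. The selectivity required is torquoselectivity, and the donor hydroxyl on C4 secures it by its established preference for outward rotation, which turns the pyranonyl group inward next to the ketene and keeps the hydroxyl away from it (no butenolide). The site of closure is unambiguous because the only other neighbour of the attachment carbon is the C4 carbonyl carbon, and exclusion of oxygen keeps 16 from going on to the 5,8-quinone.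

**Step 9**
Reactants: 16 4'-benzyloxy-5,8-dihydroxy-6,7,3',5'-tetramethoxyflavone
Product: 17 4'-benzyloxy-5-hydroxy-6,7,8,3',5'-pentamethoxyflavone
Conditions: MeI (1.05 equiv), K2CO3 (1.1 equiv), degassed acetone, rt → 40 °C, Ar
Reagents that add atoms: iodomethane, CI
Why: Williamson methylation under weak base distinguishes the two phenols, because 5-OH is locked in a hydrogen bond to the C4 carbonyl and is far less acidic and nucleophilic than the free 8-OH, a selectivity long used for 5,8-dihydroxyflavones.

**Step 10**
Reactants: 17 4'-benzyloxy-5-hydroxy-6,7,8,3',5'-pentamethoxyflavone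
Product: 18 5,4'-dihydroxy-6,7,8,3',5'-pentamethoxyflavone
Conditions: H2 (1 atm), 10% Pd/C, EtOAc–MeOH, rt, stopped after one equivalent of H2
Reagents that add atoms: none
Why: Catalytic hydrogenolysis of the benzyl aryl ether at one atmosphere is faster than reduction of the conjugated flavone C2=C3 bond and leaves methyl ethers and phenols untouched.

**Compound list**
1 | syringic acid | COc1cc(C(=O)O)cc(OC)c1O | starting material
2 | benzyl 4-(benzyloxy)-3,5-dimethoxybenzoate | COc1cc(C(=O)OCc2ccccc2)cc(OC)c1OCc1ccccc1 | intermediate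
3 | 4-(benzyloxy)-3,5-dimethoxybenzoic acid | COc1cc(C(=O)O)cc(OC)c1OCc1ccccc1 | intermediate
4 | 4-(benzyloxy)-3,5-dimethoxybenzoyl chloride | COc1cc(C(=O)Cl)cc(OC)c1OCc1ccccc1 | intermediate
5 | (E)-4-methoxybut-3-en-2-one | CO/C=C/C(C)=O | starting material
6 | 4-acetoxy-3-iodo-4-methoxybutan-2-one (diastereomer mixture, racemic, not isolated) | COC(OC(C)=O)C(I)C(C)=O | intermediate
7 | (Z)-3-iodo-4-methoxybut-3-en-2-one | CO/C=C(\I)C(C)=O | intermediate
8 | lithium (Z)-3-iodo-4-methoxybuta-1,3-dien-2-olate (not isolated) | CO/C=C(\I)C(=C)[O-].[Li+] | intermediate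
9 | (Z)-1-[4-(benzyloxy)-3,5-dimethoxyphenyl]-4-iodo-5-methoxypent-4-ene-1,3-dione (drawn as diketone, largely enolized) | CO/C=C(\I)C(=O)CC(=O)c1cc(OC)c(OCc2ccccc2)c(OC)c1 | intermediate
10 | 2-[4-(benzyloxy)-3,5-dimethoxyphenyl]-5-iodo-4H-pyran-4-one | COc1cc(-c2cc(=O)c(I)co2)cc(OC)c1OCc1ccccc1 | intermediate
11 | dimethyl squarate (3,4-dimethoxycyclobut-3-ene-1,2-dione) | COC1=C(OC)C(=O)C1=O | starting material
12 | {6-[4-(benzyloxy)-3,5-dimethoxyphenyl]-4-oxo-4H-pyran-3-yl}magnesium chloride (LiCl complex, not isolated) | COc1cc(-c2cc(=O)c([Mg]Cl)co2)cc(OC)c1OCc1ccccc1 | intermediate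
13 | (±)-4-{6-[4-(benzyloxy)-3,5-dimethoxyphenyl]-4-oxo-4H-pyran-3-yl}-4-hydroxy-2,3-dimethoxycyclobut-2-en-1-one | COC1=C(OC)C(O)(c2coc(-c3cc(OC)c(OCc4ccccc4)c(OC)c3)cc2=O)C1=O | intermediate
14 | (Z)-4-{6-[4-(benzyloxy)-3,5-dimethoxyphenyl]-4-oxo-4H-pyran-3-yl}-4-hydroxy-2,3-dimethoxybuta-1,3-dien-1-one (dienylketene, pyranonyl cis to the ketene arm, not isolated) | O=C=C(OC)/C(OC)=C(/O)c1coc(-c2cc(OC)c(OCc3ccccc3)c(OC)c2)cc1=O | intermediate
15 | (±)-2-[4-(benzyloxy)-3,5-dimethoxyphenyl]-5-hydroxy-6,7-dimethoxy-8aH-chromene-4,8-dione (not isolated) | O=C1C(OC)=C(OC)C(O)=C2C(=O)C=C(c3cc(OC)c(OCc4ccccc4)c(OC)c3)OC12 | intermediate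
16 | 4'-benzyloxy-5,8-dihydroxy-6,7,3',5'-tetramethoxyflavone | COc1cc(-c2cc(=O)c3c(O)c(OC)c(OC)c(O)c3o2)cc(OC)c1OCc1ccccc1 | intermediate
17 | 4'-benzyloxy-5-hydroxy-6,7,8,3',5'-pentamethoxyflavone | COc1cc(-c2cc(=O)c3c(O)c(OC)c(OC)c(OC)c3o2)cc(OC)c1OCc1ccccc1 | intermediate
18 | 5,4'-dihydroxy-6,7,8,3',5'-pentamethoxyflavone | COc1cc(-c2cc(=O)c3c(O)c(OC)c(OC)c(OC)c3o2)cc(OC)c1O | target

**Total step count:** 10
**Longest linear sequence:** 9 steps (1 → 2 → 3 → 4 → 9 → 10 → 13 → 16 → 17 → 18, that is steps 1, 2, 3, 5, 6, 7, 8, 9 and 10)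

**Steps most likely to fail**

**Step 8 (ring expansion).**
- What may go wrong:
  - The 6π closure has to disturb the cross-conjugated, partly aromatic pyranone, so the dienylketene may revert, dimerize or be intercepted by nucleophiles before it closes.
  - A minor inward rotation of the hydroxyl may drain material by lactonization.
  - Long heating may cause oxidative loss of the hydroquinone.
- Fallback (known chemistry, sets out from 4, comes back at 16): ring A is bought and the C8 oxygen is put in last.
  - The lithium dianion of purchasable 2-hydroxy-4,5,6-trimethoxyacetophenone (CC(=O)c1c(O)cc(OC)c(OC)c1OC; LiHMDS, THF, −78 °C) is C-aroylated with 4. This is a direct variant of the Baker–Venkataraman sequence and gives 1-[4-(benzyloxy)-3,5-dimethoxyphenyl]-3-(2-hydroxy-4,5,6-trimethoxyphenyl)propane-1,3-dione F1.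
  - Catalytic H2SO4 in AcOH cyclodehydrates this to 4'-benzyloxy-5,6,7,3',5'-pentamethoxyflavone F2.
  - BCl3 with pentamethylbenzene in CH2Cl2 removes the carbonyl-chelated 5-methyl group together with the benzyl group, giving 5,4'-dihydroxy-6,7,3',5'-tetramethoxyflavone F3.
  - One equivalent of BnBr with K2CO3 re-benzylates only the non-chelated 4'-OH, giving 4'-benzyloxy-5-hydroxy-6,7,3',5'-tetramethoxyflavone F4.
  - Elbs persulfate oxidation (K2S2O8, aq KOH–pyridine) attacks the free position para to 5-OH and gives the potassium flavon-8-yl sulfate F5. Warm dilute HCl hydrolyses it to 16.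

**Step 7 (magnesiation and addition).**
- What may go wrong:
  - The metalated pyranone may fragment by anti β-elimination of its ring oxygen.
  - iPrMgCl may attack C2, C6 or the carbonyl of the pyranone in competition with the exchange.
  - The stabilized Grignard may add to the squarate too slowly to outrun its own decay.
- Fallback (known chemistry, sets out from 4, comes back at 18): all four ring-A oxygens are bought, and the 5-OH is revealed by chelation-directed demethylation.
  - The lithium dianion of purchasable 2-hydroxy-3,4,5,6-tetramethoxyacetophenone (CC(=O)c1c(O)c(OC)c(OC)c(OC)c1OC) is aroylated with 4. This gives 1-[4-(benzyloxy)-3,5-dimethoxyphenyl]-3-(2-hydroxy-3,4,5,6-tetramethoxyphenyl)propane-1,3-dione F6.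
  - Acid cyclodehydration gives 4'-benzyloxy-5,6,7,8,3',5'-hexamethoxyflavone F7.
  - BCl3 with pentamethylbenzene (CH2Cl2, −78 → 0 °C) then cleaves the peri 5-methyl ether and the benzyl ether in one operation and delivers 18.

**Step 5 (acylation of the iodoenone enolate).**
- What may go wrong:
  - The base may induce anti elimination of HI from the iodoenone.
  - The enolate may be O-acylated.
  - Proton exchange with the product may stall the coupling.
- Fallback (sets out from 4, comes back at 9): the roles in the Claisen coupling are reversed, so that the iodoalkene unit is only ever an electrophile.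
  - Me2CuLi (THF, −78 °C) converts 4 into 1-[4-(benzyloxy)-3,5-dimethoxyphenyl]ethan-1-one F8.
  - Separately, methyl (E)-3-methoxyacrylate is iodinated with NIS/AcOH and then Et3N to methyl (Z)-2-iodo-3-methoxyacrylate F9.
  - This ester is saponified with LiOH to (Z)-2-iodo-3-methoxyacrylic acid F10, which oxalyl chloride/DMF converts into (Z)-2-iodo-3-methoxyacryloyl chloride F11.
  - Acylation of the lithium enolate of F8 (LiHMDS, two equivalents of enolate, THF, −78 °C) with F11 gives 9.

**Further compounds**
F1 | step 8 | 1-[4-(benzyloxy)-3,5-dimethoxyphenyl]-3-(2-hydroxy-4,5,6-trimethoxyphenyl)propane-1,3-dione | COc1cc(C(=O)CC(=O)c2c(O)cc(OC)c(OC)c2OC)cc(OC)c1OCc1ccccc1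
F2 | step 8 | 4'-benzyloxy-5,6,7,3',5'-pentamethoxyflavone | COc1cc(-c2cc(=O)c3c(OC)c(OC)c(OC)cc3o2)cc(OC)c1OCc1ccccc1
F3 | step 8 | 5,4'-dihydroxy-6,7,3',5'-tetramethoxyflavone | COc1cc(-c2cc(=O)c3c(O)c(OC)c(OC)cc3o2)cc(OC)c1O
F4 | step 8 | 4'-benzyloxy-5-hydroxy-6,7,3',5'-tetramethoxyflavone | COc1cc(-c2cc(=O)c3c(O)c(OC)c(OC)cc3o2)cc(OC)c1OCc1ccccc1
F5 | step 8 | potassium 4'-benzyloxy-5-hydroxy-6,7,3',5'-tetramethoxyflavon-8-yl sulfate | COc1cc(-c2cc(=O)c3c(O)c(OC)c(OC)c(OS(=O)(=O)[O-])c3o2)cc(OC)c1OCc1ccccc1.[K+]
F6 | step 7 | 1-[4-(benzyloxy)-3,5-dimethoxyphenyl]-3-(2-hydroxy-3,4,5,6-tetramethoxyphenyl)propane-1,3-dione | COc1cc(C(=O)CC(=O)c2c(O)c(OC)c(OC)c(OC)c2OC)cc(OC)c1OCc1ccccc1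
F7 | step 7 | 4'-benzyloxy-5,6,7,8,3',5'-hexamethoxyflavone | COc1cc(-c2cc(=O)c3c(OC)c(OC)c(OC)c(OC)c3o2)cc(OC)c1OCc1ccccc1
F8 | step 5 | 1-[4-(benzyloxy)-3,5-dimethoxyphenyl]ethan-1-one | COc1cc(C(C)=O)cc(OC)c1OCc1ccccc1
F9 | step 5 | methyl (Z)-2-iodo-3-methoxyacrylate | CO/C=C(\I)C(=O)OC
F10 | step 5 | (Z)-2-iodo-3-methoxyacrylic acid | CO/C=C(\I)C(=O)O
F11 | step 5 | (Z)-2-iodo-3-methoxyacryloyl chloride | CO/C=C(\I)C(=O)Cl
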